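A direct plan would take rings A and B as finished arenes and close ring C last.
It would make 1-(benzyloxy)-4-bromo-2,5-dimethoxybenzene A1 in three steps (Dakin-type oxidation of a dimethoxybenzaldehyde, benzylation, bromination), add its aryllithium to a benzyloxyacetyl Weinreb amide and acylate the resulting ketone with the ring B acid chloride to the 1,3-diketone A2.
Ring A of A2 would then be oxidised with Ce(NH4)2(NO3)6 to an acylquinone, the enol oxygen would add to it (bond O1–C8a), and reduction would give the 5,8-quinol A3; methylation at O8 and hydrogenolysis would finish.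
Weakest, the oxidative closure of ring C: an untried quinone oxa-Michael cyclisation, run with excess tetravalent cerium on the most advanced intermediate, which carries four benzyl ethers and a second electron-rich arene.
Next, the mono-methylation of the air-sensitive quinol A3: it would have to tell two phenols apart, only to put back a methyl group that the oxidation had just removed.
Third, the three-step run-up to A1: it would add no skeletal bond.

**Plan of the new route**
Retrosynthesis: ring A is cut at C4a–C5 and at C8–C8a; ring C is cut afterwards at O1–C8a and C2–C3; ring B is bought.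
Forward order: ring B (bought), then ring C as a 2-aryl-3-benzyloxy-4-pyranone, then ring A last, folded onto the pyranone.
Enabling feature: ring A is a phloroglucinol-type ring (oxygen on C5, C7, C8a) whose C4a is the nucleophilic α-carbon of the vinylogous ester O1–C8a=C4a–C4=O of ring C. C5–C6–C7 can therefore arrive as an acylketene (masked as a dioxinone) hung on C8a through the carbinol carbon C8.
No arene is oxidised and no quinone appears, because every ring A oxygen is brought in at its final oxidation level.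
No phenol has to be told from another: the 8-methoxy group is made from the only hydroxyl of an aliphatic precursor, 5-OH and 7-OH are born free, and O1–C8a exists before ring A, so the 6-methoxy isomer cannot form.
Ring A is not bought and trimmed: two of its carbons come from the pyranone and four from a formyl dioxinone made in one step.

Key step: step 8

Remark: the target is achiral; 15 and 16 are racemic at the carbinol carbon, which becomes aromatic C8 in step 8, so no stereocontrol is needed. Ar = 3,5-bis(benzyloxy)-4-methoxyphenyl; TMP = 2,2,6,6-tetramethylpiperidide.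

**Step 1**
Reactants: 1 3,5-dihydroxy-4-methoxybenzoic acid
Product: 3 3,5-bis(benzyloxy)-4-methoxybenzoic acid, via benzyl ester 2 (not isolated)
Conditions: BnBr (3.3 equiv), K2CO3, DMF, 60 °C; then KOH, MeOH–H2O, 60 °C; aq HCl
Reagents that add atoms: benzyl bromide, BrCc1ccccc1; potassium hydroxide, [K+].[OH-]
Why: Williamson O-alkylation of both phenoxides and the carboxylate, followed in the same flask by saponification of the benzyl ester (acyl–oxygen cleavage), to which aryl benzyl and methyl ethers are inert.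

**Step 2**
Reactants: 3 3,5-bis(benzyloxy)-4-methoxybenzoic acid
Product: 4 3,5-bis(benzyloxy)-4-methoxybenzoyl chloride
Conditions: (COCl)2, DMF (cat.), CH2Cl2, 0 °C → rt
Reagents that add atoms: oxalyl chloride, O=C(Cl)C(=O)Cl
Why: Acid chloride formation under Vilsmeier-type DMF catalysis runs cold and gives only gaseous by-products, so the ethers are not at risk.

**Step 3**
Reactants: 5 benzyloxyacetyl chloride; 6 ethyl vinyl ether
Product: 8 (E)-1-(benzyloxy)-4-ethoxybut-3-en-2-one, via chloro ether 7 (not isolated)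
Conditions: 6 (3 equiv), CH2Cl2, 0 °C → rt; then pyridine, 0 °C → rt
Reagents that add atoms: none
Why: Electrophilic acylation of an enol ether by an activated α-alkoxy acid chloride should give the β-chloro ether, which loses HCl to the conjugated push–pull enone (E isomer favoured), as in the usual preparation of β-alkoxyvinyl ketones.

**Step 4**
Reactants: 8 (E)-1-(benzyloxy)-4-ethoxybut-3-en-2-one; 4 3,5-bis(benzyloxy)-4-methoxybenzoyl chloride
Product: 11 3-(benzyloxy)-2-[3,5-bis(benzyloxy)-4-methoxyphenyl]-4H-pyran-4-one, via lithium enolate 9 (not isolated), via diketone 10 (not isolated)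
Conditions: LiN(SiMe3)2 (2.2 equiv), THF, −78 °C; then 4, −78 → 0 °C; then CF3CO2H, CH2Cl2, rt
Reagents that add atoms: none
Why: Claisen-type C-acylation of the chelated (Z)-lithium enolate (the second equivalent of base takes up the more acidic diketone), then acid-catalysed 6-endo-trig oxa-Michael addition of the aryl ketone enol to the β-ethoxy enone and loss of ethanol, the γ-pyranone synthesis from β-alkoxy enones and acid chlorides, which closes ring C with O1 bonded to C2 and to the future C8a.

**Step 5**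
Reactants: 12 2,2,6-trimethyl-4H-1,3-dioxin-4-one
Product: 13 2,2-dimethyl-4-oxo-4H-1,3-dioxine-6-carbaldehyde
Conditions: SeO2 (1.2 equiv), 1,4-dioxane, 80 °C
Reagents that add atoms: selenium dioxide, O=[Se]=O
Why: Riley oxidation (ene reaction, then 2,3-sigmatropic shift) of the vinylogous methyl group, as with 2-methylchromones and 4-methylcoumarins, run below the temperature at which the dioxinone loses acetone.

**Step 6**
Reactants: 11 3-(benzyloxy)-2-[3,5-bis(benzyloxy)-4-methoxyphenyl]-4H-pyran-4-one; 13 2,2-dimethyl-4-oxo-4H-1,3-dioxine-6-carbaldehyde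
Product: 15 6-{[5-(benzyloxy)-6-[3,5-bis(benzyloxy)-4-methoxyphenyl]-4-oxo-4H-pyran-2-yl](hydroxy)methyl}-2,2-dimethyl-4H-1,3-dioxin-4-one (racemic), via bis(pyranonyl)zinc 14 (not isolated)
Conditions: TMP2Zn·2MgCl2·2LiCl (0.6 equiv), THF, −30 → 0 °C; then 13 (1.2 equiv), 0 °C → rt; aq NH4Cl
Reagents that add atoms: none
Why: Deprotonative zincation of the 4-pyranone at C6–H, the C–H next to the ring oxygen, by a hindered TMP-zinc amide in the presence of MgCl2 (expected to sit between O4 and the 3-benzyloxy oxygen, acidifying the vinylogous C6–H and keeping the base from C5), followed by MgCl2-promoted 1,2-addition of the zinc reagent to the reactive aldehyde; the new carbinol stereocentre is racemic and is lost in step 8.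

**Step 7**
Reactants: 15 6-{[5-(benzyloxy)-6-[3,5-bis(benzyloxy)-4-methoxyphenyl]-4-oxo-4H-pyran-2-yl](hydroxy)methyl}-2,2-dimethyl-4H-1,3-dioxin-4-one
Product: 16 6-{[5-(benzyloxy)-6-[3,5-bis(benzyloxy)-4-methoxyphenyl]-4-oxo-4H-pyran-2-yl](methoxy)methyl}-2,2-dimethyl-4H-1,3-dioxin-4-one (racemic)
Conditions: MeI (10 equiv), Ag2O (3 equiv), 4 Å MS, CH2Cl2, rt, dark
Reagents that add atoms: iodomethane, CI
Why: Purdie methylation of the only hydroxyl group in the molecule under non-basic conditions that spare the acidic C–H beside it; this methyl becomes the 8-methoxy group, and the ether also blocks lactonisation of the later ketene to a tetronic acid.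

**Step 8**
Reactants: 16 6-{[5-(benzyloxy)-6-[3,5-bis(benzyloxy)-4-methoxyphenyl]-4-oxo-4H-pyran-2-yl](methoxy)methyl}-2,2-dimethyl-4H-1,3-dioxin-4-one
Product: 18 3-(benzyloxy)-2-[3,5-bis(benzyloxy)-4-methoxyphenyl]-5,7-dihydroxy-8-methoxy-4H-chromen-4-one, via acylketene 17 (not isolated)
Conditions: toluene (0.005 M), 110 °C, Ar, slow distillation of acetone
Reagents that add atoms: none
Why: Proposed new method: heating triggers the known retro-hetero-Diels–Alder loss of acetone from the dioxinone to give acylketene 17, whose ketone enolises towards the acidic C8–H to the hydroxydienylketene C5=C6–C7(OH)=C8(OMe)–C8a=C4a; this closes by 6π electrocyclisation (equivalently, C-acylation of the nucleophilic pyranone α-carbon C4a by the ketene carbon C5), and tautomerisation of the cyclohexadienone gives the phenol. The closest known reaction types are the dienylketene electrocyclisation that ends the Danheiser benzannulation and the thermal cyclisation of arylacetyl ketenes (from dioxinones or acyl Meldrum's acids) to 1,3-dihydroxynaphthalenes; a 4-pyranone C–H has not served as the acceptor. Ring A closes in a 6π-electrocyclic mode by forming C4a–C5 only; no stereocentre is created and the one at C8 disappears. The step needs C-acylation at C4a rather than O-acylation or ketene dimerisation: the only hydroxyl was methylated in step 7, O4 could only close an eight-membered ring, attack by the ring oxygen or the methoxy oxygen is reversible, capture by the phenol of the product gives an aryl β-keto ester that re-forms the ketene at this temperature, and high dilution suppresses dimerisation. Because O1–C8a already exists, the oxygen at C5 can only end up peri to C4=O, so 5-OH, 7-OH and 8-OMe arise in place.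

**Step 9**
Reactants: 18 3-(benzyloxy)-2-[3,5-bis(benzyloxy)-4-methoxyphenyl]-5,7-dihydroxy-8-methoxy-4H-chromen-4-one
Product: 19 2-(3,5-dihydroxy-4-methoxyphenyl)-3,5,7-trihydroxy-8-methoxy-4H-chromen-4-one (CNP0103387.0)
Conditions: H2 (1 atm), 10% Pd/C, THF–MeOH, rt
Reagents that add atoms: none
Why: Catalytic hydrogenolysis should cleave the three benzyl ethers, while the methyl ethers and the fully substituted, conjugated C2=C3 bond of the flavonol are inert.

**Compound list**
1 | 3,5-dihydroxy-4-methoxybenzoic acid | COc1c(O)cc(C(=O)O)cc1O | starting material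
2 | benzyl 3,5-bis(benzyloxy)-4-methoxybenzoate | COc1c(OCc2ccccc2)cc(C(=O)OCc2ccccc2)cc1OCc1ccccc1 | intermediate
3 | 3,5-bis(benzyloxy)-4-methoxybenzoic acid | COc1c(OCc2ccccc2)cc(C(=O)O)cc1OCc1ccccc1 | intermediate
4 | 3,5-bis(benzyloxy)-4-methoxybenzoyl chloride | COc1c(OCc2ccccc2)cc(C(=O)Cl)cc1OCc1ccccc1 | intermediate
5 | benzyloxyacetyl chloride | O=C(Cl)COCc1ccccc1 | starting material
6 | ethyl vinyl ether | CCOC=C | starting material
7 | 1-(benzyloxy)-4-chloro-4-ethoxybutan-2-one (racemic) | CCOC(Cl)CC(=O)COCc1ccccc1 | intermediate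
8 | (E)-1-(benzyloxy)-4-ethoxybut-3-en-2-one | CCO/C=C/C(=O)COCc1ccccc1 | intermediate
9 | lithium (1Z,3E)-1-(benzyloxy)-4-ethoxybuta-1,3-dien-2-olate | [Li]O/C(=C\OCc1ccccc1)/C=C/OCC | intermediate
10 | (E)-2-(benzyloxy)-1-[3,5-bis(benzyloxy)-4-methoxyphenyl]-5-ethoxypent-4-ene-1,3-dione (racemic, enolisable) | CCO/C=C/C(=O)C(OCc1ccccc1)C(=O)c1cc(OCc2ccccc2)c(OC)c(OCc2ccccc2)c1 | intermediate
11 | 3-(benzyloxy)-2-[3,5-bis(benzyloxy)-4-methoxyphenyl]-4H-pyran-4-one | COc1c(OCc2ccccc2)cc(-c2occc(=O)c2OCc2ccccc2)cc1OCc1ccccc1 | intermediate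
12 | 2,2,6-trimethyl-4H-1,3-dioxin-4-one | CC1=CC(=O)OC(C)(C)O1 | starting material
13 | 2,2-dimethyl-4-oxo-4H-1,3-dioxine-6-carbaldehyde | O=CC1=CC(=O)OC(C)(C)O1 | intermediate
14 | bis{5-(benzyloxy)-6-[3,5-bis(benzyloxy)-4-methoxyphenyl]-4-oxo-4H-pyran-2-yl}zinc | O=c1cc([Zn]c2cc(=O)c(OCc3ccccc3)c(-c3cc(OCc4ccccc4)c(OC)c(OCc4ccccc4)c3)o2)oc(-c2cc(OCc3ccccc3)c(OC)c(OCc3ccccc3)c2)c1OCc1ccccc1 | intermediate
15 | 6-{[5-(benzyloxy)-6-[3,5-bis(benzyloxy)-4-methoxyphenyl]-4-oxo-4H-pyran-2-yl](hydroxy)methyl}-2,2-dimethyl-4H-1,3-dioxin-4-one (racemic) | CC1(C)OC(=O)C=C(C(O)c2cc(=O)c(OCc3ccccc3)c(-c3cc(OCc4ccccc4)c(OC)c(OCc4ccccc4)c3)o2)O1 | intermediate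
16 | 6-{[5-(benzyloxy)-6-[3,5-bis(benzyloxy)-4-methoxyphenyl]-4-oxo-4H-pyran-2-yl](methoxy)methyl}-2,2-dimethyl-4H-1,3-dioxin-4-one (racemic) | CC1(C)OC(=O)C=C(C(OC)c2cc(=O)c(OCc3ccccc3)c(-c3cc(OCc4ccccc4)c(OC)c(OCc4ccccc4)c3)o2)O1 | intermediate
17 | 4-{5-(benzyloxy)-6-[3,5-bis(benzyloxy)-4-methoxyphenyl]-4-oxo-4H-pyran-2-yl}-4-methoxybut-1-ene-1,3-dione (acylketene) | O=C=CC(=O)C(OC)c1cc(=O)c(OCc2ccccc2)c(-c2cc(OCc3ccccc3)c(OC)c(OCc3ccccc3)c2)o1 | intermediate
18 | 3-(benzyloxy)-2-[3,5-bis(benzyloxy)-4-methoxyphenyl]-5,7-dihydroxy-8-methoxy-4H-chromen-4-one | COc1c(OCc2ccccc2)cc(-c2oc3c(OC)c(O)cc(O)c3c(=O)c2OCc2ccccc2)cc1OCc1ccccc1 | intermediate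
19 | 2-(3,5-dihydroxy-4-methoxyphenyl)-3,5,7-trihydroxy-8-methoxy-4H-chromen-4-one | COc1c(O)cc(-c2oc3c(OC)c(O)cc(O)c3c(=O)c2O)cc1O | target

**Step count and risks**
Total steps: 9. Longest linear sequence: 7 steps (steps 1, 2, 4, 6, 7, 8, 9).

Most likely to fail:

1. Step 8 (proposed new method). The acylketene may be consumed by dimerisation, or by capture at oxygen (methyl transfer from the 8-methoxy group), faster than C4a is acylated. The fallback uses known chemistry, sets out from 16 and comes back at 18. Heating 16 with methanol (toluene–MeOH, 110 °C, sealed tube) should trap the ketene, by the usual alcoholysis of dioxinones, as methyl 4-{5-(benzyloxy)-6-[3,5-bis(benzyloxy)-4-methoxyphenyl]-4-oxo-4H-pyran-2-yl}-4-methoxy-3-oxobutanoate F1. Mg(OMe)2 in MeOH at reflux, then aq HCl, should fold F1 to 18 by Claisen (Dieckmann-type) condensation of C4a onto the ester, the base-mediated cyclisation used for pyranone-masked β-polyketo esters.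

2. Step 6. Deprotonation may occur at C5, next to the carbonyl group, instead of C6, or the zinc reagent may fail to add to the aldehyde. The fallback reverses the polarity of the C8–C8a bond and places a leaving group at C6 by ring construction; it sets out from 5 and 4 and comes back at 18.
   - Acylation of 1,1-bis(methylsulfanyl)ethene with 5 (pyridine, CH2Cl2) should give 1-(benzyloxy)-4,4-bis(methylsulfanyl)but-3-en-2-one F2.
   - Its enolate, lithium (Z)-1-(benzyloxy)-4,4-bis(methylsulfanyl)buta-1,3-dien-2-olate F3 (LiN(SiMe3)2, THF, −78 °C), and 4 should give 2-(benzyloxy)-1-[3,5-bis(benzyloxy)-4-methoxyphenyl]-5,5-bis(methylsulfanyl)pent-4-ene-1,3-dione F4.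
   - F4 should close with loss of methanethiol (CF3CO2H) to 3-(benzyloxy)-2-[3,5-bis(benzyloxy)-4-methoxyphenyl]-6-(methylsulfanyl)-4H-pyran-4-one F5.
   - mCPBA (2.2 equiv, CH2Cl2, 0 °C) should give 3-(benzyloxy)-2-[3,5-bis(benzyloxy)-4-methoxyphenyl]-6-(methanesulfonyl)-4H-pyran-4-one F6.
   - The γ-carbon of the dilithium dianion of methyl 4-methoxy-3-oxobutanoate F7 (LiN(iPr)2, 2.1 equiv, THF, −78 °C) should displace methanesulfinate at C6 by addition–elimination to give F1, which carries the 8-methoxy group from the start and is cyclised to 18 as described for step 8.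

3. Step 4. The enolate may be acylated at oxygen (enol ester) instead of carbon. The fallback replaces the acylation by an aldol addition and oxidation; it sets out from 4 and comes back at 10. Reduction of 4 with LiAlH(OtBu)3 (THF, −78 °C) should give 3,5-bis(benzyloxy)-4-methoxybenzaldehyde F8. Addition of enolate 9, which can react with an aldehyde only through carbon, should give (E)-4-(benzyloxy)-5-[3,5-bis(benzyloxy)-4-methoxyphenyl]-1-ethoxy-5-hydroxypent-1-en-3-one F9 as a mixture of diastereomers. Dess–Martin periodinane should oxidise F9 to 10, which closes to 11 with CF3CO2H as in step 4.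

**Further compounds**
F1 | step 8 | methyl 4-{5-(benzyloxy)-6-[3,5-bis(benzyloxy)-4-methoxyphenyl]-4-oxo-4H-pyran-2-yl}-4-methoxy-3-oxobutanoate (racemic) | COC(=O)CC(=O)C(OC)c1cc(=O)c(OCc2ccccc2)c(-c2cc(OCc3ccccc3)c(OC)c(OCc3ccccc3)c2)o1
F2 | step 6 | 1-(benzyloxy)-4,4-bis(methylsulfanyl)but-3-en-2-one | CSC(SC)=CC(=O)COCc1ccccc1
F3 | step 6 | lithium (Z)-1-(benzyloxy)-4,4-bis(methylsulfanyl)buta-1,3-dien-2-olate | [Li]O/C(=C\OCc1ccccc1)C=C(SC)SC
F4 | step 6 | 2-(benzyloxy)-1-[3,5-bis(benzyloxy)-4-methoxyphenyl]-5,5-bis(methylsulfanyl)pent-4-ene-1,3-dione | CSC(SC)=CC(=O)C(OCc1ccccc1)C(=O)c1cc(OCc2ccccc2)c(OC)c(OCc2ccccc2)c1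
F5 | step 6 | 3-(benzyloxy)-2-[3,5-bis(benzyloxy)-4-methoxyphenyl]-6-(methylsulfanyl)-4H-pyran-4-one | COc1c(OCc2ccccc2)cc(-c2oc(SC)cc(=O)c2OCc2ccccc2)cc1OCc1ccccc1
F6 | step 6 | 3-(benzyloxy)-2-[3,5-bis(benzyloxy)-4-methoxyphenyl]-6-(methanesulfonyl)-4H-pyran-4-one | COc1c(OCc2ccccc2)cc(-c2oc(S(C)(=O)=O)cc(=O)c2OCc2ccccc2)cc1OCc1ccccc1
F7 | step 6 | dilithium dianion of methyl 4-methoxy-3-oxobutanoate | [Li+].[Li+].COC(=O)C=C([O-])[CH-]OC
F8 | step 4 | 3,5-bis(benzyloxy)-4-methoxybenzaldehyde | COc1c(OCc2ccccc2)cc(C=O)cc1OCc1ccccc1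
F9 | step 4 | (E)-4-(benzyloxy)-5-[3,5-bis(benzyloxy)-4-methoxyphenyl]-1-ethoxy-5-hydroxypent-1-en-3-one | CCO/C=C/C(=O)C(OCc1ccccc1)C(O)c1cc(OCc2ccccc2)c(OC)c(OCc2ccccc2)c1
A1 | direct plan | 1-(benzyloxy)-4-bromo-2,5-dimethoxybenzene | COc1cc(Br)c(OC)cc1OCc1ccccc1
A2 | direct plan | 2-(benzyloxy)-1-[4-(benzyloxy)-2,5-dimethoxyphenyl]-3-[3,5-bis(benzyloxy)-4-methoxyphenyl]propane-1,3-dione | COc1cc(C(=O)C(OCc2ccccc2)C(=O)c2cc(OCc3ccccc3)c(OC)c(OCc3ccccc3)c2)c(OC)cc1OCc1ccccc1
A3 | direct plan | 3,7-bis(benzyloxy)-2-[3,5-bis(benzyloxy)-4-methoxyphenyl]-5,8-dihydroxy-4H-chromen-4-one | COc1c(OCc2ccccc2)cc(-c2oc3c(O)c(OCc4ccccc4)cc(O)c3c(=O)c2OCc2ccccc2)cc1OCc1ccccc1
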